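We have no constants for this flask, so we read times from the runs instead.

| flask | G | Z | J | time |
|---|---|---|---|---|
| grey | 0.120 M | 0.144 M | 0.00360 M |  |
| ochre | 0.120 M | 0.144 M | 0.00540 M |  |
| violet | 0.360 M | 0.144 M | 0.00360 M |  |
| amber | 0.120 M | 0.0720 M | 0.00360 M |  |
| red | 0.240 M | 0.0480 M | 0.00360 M | 16 min |

| run | time / min | [E] / M |
|---|---|---|
| grey run | 0.71 | 0.0039 |
| grey run | 2.2 | 0.0110 |
| grey run | 4.1 | 0.0195 |
| grey run | 6.5 | 0.0287 |
| grey run | 9.3 | 0.0371 |
| grey run | 13 | 0.0464 |
| grey run | 16 | 0.0522 |
| ochre run | 0.71 | 0.0054 |
| ochre run | 2.2 | 0.0175 |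
| ochre run | 4.1 | 0.0292 |
| ochre run | 6.5 | 0.0410 |
| ochre run | 9.3 | 0.0526 |
| ochre run | 13 | 0.0652 |
| ochre run | 16 | 0.0727 |
| violet run | 0.71 | 0.0078 |
| violet run | 2.2 | 0.0221 |
| violet run | 4.1 | 0.0389 |
| violet run | 6.5 | 0.0532 |
| violet run | 9.3 | 0.0685 |
| violet run | 13 | 0.0822 |
| violet run | 16 | 0.0900 |
| amber run | 0.71 | 0.0021 |
| amber run | 2.2 | 0.0058 |
| amber run | 4.1 | 0.0116 |
| amber run | 6.5 | 0.0168 |
| amber run | 9.3 | 0.0227 |
| amber run | 13 | 0.0286 |
| amber run | 16 | 0.0320 |

(readings scatter by 4 × 10⁻⁴ M)

1. reaction order in [G] at the outset, round the charge of the grey run, defined at two percent of the G turned into E (one fixed amount of E, the same in the runs compared)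
2. reaction order in [Z] at the outset, round the charge of the grey run, defined at two percent of the G turned into E
3. E in the red run at 16 min, as a share of the G charged

- Overall: G + Z -> E, with J as catalyst.
- Constant volume, constant temperature.
- What is held in complexes is read along with the free species.
- "The second partner" is Z.
- An order is taken over about fifteen percent of the charge, up and down.

Over the first 2.2 min, the grey flask makes E at 0.00500 M min⁻¹. From the same reading, violet against grey gives an average order in G of 0.635. Grey against amber gives an average order in Z of 0.923. These span wide steps in the charge, so they are not yet the local orders asked for. Scaling grey by them, we reckon the opening rate of the red flask: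

rate in red = 0.00282 M min⁻¹

Dividing the red charges of Z and G by that rate gives a ladder of times:

lifetime of Z: 17.0 min

lifetime of G: 85.2 min

We carry one quantity, the lifetime of Z: its charge divided by the opening rate.

On the first rung, Z is the limiting reagent in the red flask, with a smaller charge than G, and 16 min is 0.941 lifetimes of Z.

On the top rung, G lasts much longer than the time asked. Because of that gap, G stays near its charge, and we treat red as pseudo-first-order in Z, whose order reads close to one. We make no allowance for the small fall in G.

share of Z used = 1 − exp(−t/lifetime) = 60.9 %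

share of G turned into E = 12.2 %

The forecast gives 0.74 for G, between 0.62 and 0.86, and 0.86 for Z, between 0.72 and 1. For red it gives 12 %, between 10.8 % and 13.2 %. Its order in G is higher than ours because it reads the slowing with G as something “which points to saturation”. Its red figure carries “a roughly 10% drag”, and ours carries none.

The flask gives orders of 0.67 in G and 0.79 in Z, and E in red at 16 min is 12.4 % of the G charged, within the forecast's range.

    J + G ⇌ JG, settled at all times (11.10 M⁻¹)
    J + Z ⇌ JZ, settled at all times (5.790 M⁻¹)
    JG + JZ → E + 2 J (1608 M⁻¹ min⁻¹)
    G + Z → E (0.1902 M⁻¹ min⁻¹)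
    E + Z → Q (0.1176 M⁻¹ min⁻¹)

The step of E with Z to Q makes no difference that counts to that share. The lifetime of Z carries to the violet flask, where the reading gives 14.3 min. There a quarter of the G charged is 62.5 % of the Z charged, and the count reaches that share at 14.1 min. The violet flask takes longer, at 16.0 min.

The earlier runs and the new flask were generated by integration with constants of no real substance; noise was put on by code.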